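## The problem

The target is a cis-fused bicyclo[5.3.0]decane. The seven-membered ring is numbered C1 (ester carbon), C2, C3 (methyl-bearing fusion carbon), C7 (hydroxyl-bearing fusion carbon), C8, C9, C10 (methyl carbinol); the five-membered ring is C3, C4, C5, C6 (isopropyl carbon), C7. It has five stereocentres. The C3 methyl, C7 hydroxyl and C6 isopropyl lie on one face (β); the C1 ester is also β and the C10 hydroxyl is α, so C1/C10 is a trans diol monoester. Only C6 can be taken from the chiral pool. It has to set the quaternary C3 and the tertiary carbinol C7; C7 then has to set C1 across the ring, and C1 has to set C10. The two tertiary alcohols are prone to dehydration. The C7 hydroxyl also lies across the ring from C10 and would trap a cation or an α-epoxide there as a bridging ether. The aryl ester does not survive hydride or strong base, so it must come late. The key step rests on one feature: C7 carries oxygen and its ring neighbour C8 is an unsubstituted methylene, so C7–O and C7–C8 can be a spiro-epoxide on the cyclopentane, and C9 can be the carbanion of an allyl sulfone whose (Z)-alkene C1=C10 is the cis double bond of a cycloheptene. One complication follows: after ring closure the allyl unit C9–C10–C1 has two secondary termini, so sulfur cannot be removed through a free allyl anion without losing the alkene position.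

## Retrosynthesis

**27 to 25 (C10–O).** The C10 hydroxyl is added last, by Markovnikov hydration of the C9=C10 alkene of ester 25 through a hydrogen-atom-transfer (radical) process. An acid-mediated hydration or epoxide opening would place a cation at C10 within reach of the C7 hydroxyl. Acylating a triol last would give up the shielding of the β face by the C1 ester. The forward step must deliver oxygen to the α face of a tertiary radical.

**25 to 23 to 22 to 21 (C1–O, removal of sulfur).** Ester 25 comes from allylic diol 23 and acid chloride 24. Diol 23 comes from epoxy sulfone 22 by reductive cleavage of the C9–S bond with opening of the adjacent epoxide. Epoxide 22 comes from alkene 21 by hydroxyl-directed epoxidation. Plain reductive desulfonylation of 21 was set aside because the allyl anion could be protonated at C9 or at C1. In the chosen order the sulfone is spent in a regiodefined elimination that also reveals the C1 oxygen. The forward sequence asks the C7 hydroxyl to deliver oxygen to the β face of C1=C10.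

**21 to 20 (C8–C9, the seven-membered ring).** Cutting C8–C9 turns the bicycle into a cyclopentane with one side chain, epoxy sulfone 20. No other single cut in the large ring leaves both the C7 oxygen and a stabilised carbanion in place. The forward reaction needs attack at C8 rather than C7, α-attack of the allyl anion, and a (Z)-alkene.

**20 to 17 to 16 to 14 (C9–S, C1=C10).** Sulfone 20 comes from (Z)-allylic alcohol 17 and sulfinate 18, and 17 from (Z)-enoate 16. Enoate 16 is cut at C1=C10 to aldehyde 14 and phosphonate 15. Alkylating a ketone enolate with a bromo allyl sulfone would be shorter, but the enolate can deprotonate the sulfone and the reagent can lose HBr. A Z-selective olefination sets the geometry in a separate step.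

**14 to 13 to 11 (C7–C8 and C8–O).** Aldehyde 14 comes from ester 13. The spiro-epoxide of 13 is cut to ketone 11 and a sulfur ylide from 12. Peracid epoxidation of alkene 9 would put the oxygen on the open α face. Ylide addition puts the methylene there and leaves the oxygen β, which is what the target needs.

**11 to 9 to 6 + 7 (C2–C3).** Ketone 11 comes from methylene compound 9 by ozonolysis. Ester 9 is cut at C2–C3 by a Claisen rearrangement of allylic alcohol 6 with orthoester 7. This builds the quaternary centre without a ketone enolate, so there is no question of which α-carbon is deprotonated and C6 is never enolised. The forward step must form the bond on the face away from the C6 isopropyl group.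

**6 to 5 to 4 to 2 to 1.** Alcohol 6 comes from enal 5, 5 from keto aldehyde 4 by aldol condensation, 4 from alkene 2 by ozonolysis, and 2 from (S)-limonene 1 by selective hydrogenation. The C4 centre of 1 becomes C6 of the target and is the only purchased stereocentre.

## Roads not taken

**Alternative 1:** The cut is C6–C7. A chiral Lewis acid would activate one of the two enantiotopic ketones of dione A1, and the trisubstituted alkene would add through C6 with hydrogen transfer from a methyl group to give hydroxy ketone A2.
- Merits: the precursor is achiral and easy to picture, and one step would set C3, C6 and C7 and close the cyclopentane. The bicycle is reached in far fewer steps than the twelve needed for 21.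
- Weak points: an enantioselective ketone-ene desymmetrisation of a seven-membered 1,3-dione has no close model. A2 carries its carbonyl at C2, where the target has a methylene, while C1 and C10 are bare. The ester oxygen, the C10 methyl and the C10 hydroxyl would need a carbonyl transposition and two further stereocentres set far from any control element.
- Comparison: this road is clearly shorter to the ring system. The chosen plan sets against it that ring closure leaves an alkene and a sulfone exactly at C1, C9 and C10, which four steps convert into the final pattern.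

**Alternative 2:** The cuts are C3–C7 and C1–C10. The oxyallyl cation from α-chloro ketone A3 would add across the tethered furan to give the oxygen-bridged tricycle A4.
- Merits: both carbocycles and the quaternary C3 form in one step, and the furan oxygen supplies the oxygens at C7 and C10. This is more convergent than the chosen plan.
- Weak points: the bridge holds the C10 oxygen on the face of the C7 oxygen, whereas the target has it on the opposite face, so a C–O bond would have to be broken and remade with inversion. The ketone sits at C2 and must be moved to C1. Bond formation joins two fully substituted carbons, and the only control of facial selectivity is the C6 centre in the tether.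
- Comparison: the ring construction is more economical, but the product is further from the target's oxidation pattern than 21.

**Alternative 3:** The cut is C3–C7 across a ten-membered ring. SmI2 would reduce enedione A5, and the C7 ketyl would add to enone carbon C3 to give hydroxy ketone A6.
- Merits: A6 already has the C1 carbonyl, the C10 methyl, the C7 hydroxyl and the cis fusion. Hydroxylation at C10, reduction at C1 and acylation would finish, with no sulfur to remove. This end game is shorter than the chosen one.
- Weak points: A5 is a medium ring with a trisubstituted enone and an epimerisable C6 centre, so making it is a problem of the same size as the target. The stereochemistry of the transannular closure depends on the ring conformation, which one isopropyl group may not control.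
- Comparison: if A5 were at hand this would be the shortest road. The chosen plan offers an open-chain precursor made by standard reactions and stereocentres set one at a time.

Key step: step 12

Assumption: phosphonate 15 is taken as a purchased reagent, and the configuration at the sulfonyl-bearing C9 of 21 and 22 is left open because C9 becomes trigonal in step 14.

## Route

Step 1
Reactants: 1 (S)-(−)-limonene
Product: 2 (4S)-1-methyl-4-(propan-2-yl)cyclohex-1-ene
Conditions: H2 (1 atm), RhCl(PPh3)3 (cat.), PhH–EtOH, 25 °C
Reagents that add atoms: none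
Why: Homogeneous catalytic hydrogenation reduces the 1,1-disubstituted isopropenyl alkene much faster than the trisubstituted ring alkene; the stereocentre is not touched.

Step 2
Reactants: 2 (4S)-1-methyl-4-(propan-2-yl)cyclohex-1-ene
Product: 4 (3S)-6-oxo-3-(propan-2-yl)heptanal, via ozonide 3 (not isolated)
Conditions: O3, CH2Cl2, −78 °C; then PPh3, −78 to 25 °C
Reagents that add atoms: ozone, [O-][O+]=O
Why: Ozonolysis with reductive work-up cleaves the only alkene to the keto aldehyde; the stereocentre is α to neither carbonyl and cannot epimerise.

Step 3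
Reactants: 4 (3S)-6-oxo-3-(propan-2-yl)heptanal
Product: 5 (5R)-2-methyl-5-(propan-2-yl)cyclopent-1-ene-1-carbaldehyde
Conditions: piperidine (cat.), AcOH (cat.), PhH, reflux, water removal
Reagents that add atoms: none
Why: Intramolecular aldol condensation under amine–acid catalysis: the enamine of the aldehyde attacks the methyl ketone to close the five-membered ring, and dehydration gives the conjugated enal, the known mode for 6-oxoheptanals under these conditions; the isopropyl centre is not enolised.

Step 4
Reactants: 5 (5R)-2-methyl-5-(propan-2-yl)cyclopent-1-ene-1-carbaldehyde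
Product: 6 [(5R)-2-methyl-5-(propan-2-yl)cyclopent-1-en-1-yl]methanol
Conditions: NaBH4, CeCl3·7H2O, MeOH, 0 °C
Reagents that add atoms: none
Why: Luche reduction gives clean 1,2-reduction of the hindered enal to the primary allylic alcohol.

Step 5
Reactants: 6 [(5R)-2-methyl-5-(propan-2-yl)cyclopent-1-en-1-yl]methanol; 7 triethyl orthoacetate
Product: 9 ethyl 2-[(1R,3R)-1-methyl-2-methylidene-3-(propan-2-yl)cyclopentyl]acetate, via ketene acetal 8 (not isolated)
Conditions: MeC(OEt)3 (excess), EtCO2H (cat.), 140 to 170 °C, EtOH distilled off
Reagents that add atoms: none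
Why: Johnson–Claisen rearrangement: exchange and loss of ethanol give ketene acetal 8, whose [3,3] shift forms C2–C3 and the exocyclic C7=C8 alkene. The tether hangs from C7 next to C6, so the chair transition state on the face away from the isopropyl group should be favoured; the acetate arm then ends up trans and the methyl cis to isopropyl (C3 set by C6).

Step 6
Reactants: 9 ethyl 2-[(1R,3R)-1-methyl-2-methylidene-3-(propan-2-yl)cyclopentyl]acetate
Product: 11 ethyl 2-[(1R,3R)-1-methyl-2-oxo-3-(propan-2-yl)cyclopentyl]acetate, via ozonide 10 (not isolated)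
Conditions: O3, CH2Cl2, −78 °C; then PPh3, −78 to 25 °C
Reagents that add atoms: ozone, [O-][O+]=O
Why: Ozonolysis of the 1,1-disubstituted alkene gives the C7 ketone; the neutral reductive work-up should leave the now enolisable C6 centre untouched.

Step 7
Reactants: 11 ethyl 2-[(1R,3R)-1-methyl-2-oxo-3-(propan-2-yl)cyclopentyl]acetate; 12 trimethylsulfonium iodide
Product: 13 ethyl 2-[(3S,4R,7R)-4-methyl-7-(propan-2-yl)-1-oxaspiro[2.4]heptan-4-yl]acetate
Conditions: Me3S+ I− (1.3 equiv), n-BuLi (1.2 equiv), THF, −10 °C; then 11, −10 to 0 °C
Reagents that add atoms: none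
Why: Corey–Chaykovsky epoxidation: dimethylsulfonium methylide adds irreversibly to the ketone from the α face, which carries only the C6 hydrogen and the acetate arm, while the β face carries both methyl and isopropyl. The betaine closes, so the methylene C8 is α and the oxygen β (C7 set by C6 and C3). The ester should be left alone at this temperature.

Step 8
Reactants: 13 ethyl 2-[(3S,4R,7R)-4-methyl-7-(propan-2-yl)-1-oxaspiro[2.4]heptan-4-yl]acetate
Product: 14 2-[(3S,4R,7R)-4-methyl-7-(propan-2-yl)-1-oxaspiro[2.4]heptan-4-yl]acetaldehyde
Conditions: i-Bu2AlH (1.1 equiv), PhMe, −78 °C; aq. potassium sodium tartrate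
Reagents that add atoms: none
Why: Partial reduction of an ester next to a quaternary carbon stops at the tetrahedral aluminate at −78 °C and gives the aldehyde on work-up; the hindered 2,2-disubstituted epoxide is inert at this temperature.

Step 9
Reactants: 14 2-[(3S,4R,7R)-4-methyl-7-(propan-2-yl)-1-oxaspiro[2.4]heptan-4-yl]acetaldehyde; 15 ethyl 2-[bis(2,2,2-trifluoroethoxy)phosphoryl]propanoate
Product: 16 ethyl (2Z)-2-methyl-4-[(3S,4R,7R)-4-methyl-7-(propan-2-yl)-1-oxaspiro[2.4]heptan-4-yl]but-2-enoate
Conditions: KN(SiMe3)2, 18-crown-6, THF, −78 °C
Reagents that add atoms: none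
Why: Still–Gennari olefination: the trifluoroethyl phosphonate under dissociating conditions eliminates fast from the kinetic adduct and gives the (Z)-α-methyl enoate; this sets the C1=C10 geometry, and the ester carbon becomes C9.

Step 10
Reactants: 16 ethyl (2Z)-2-methyl-4-[(3S,4R,7R)-4-methyl-7-(propan-2-yl)-1-oxaspiro[2.4]heptan-4-yl]but-2-enoate
Product: 17 (2Z)-2-methyl-4-[(3S,4R,7R)-4-methyl-7-(propan-2-yl)-1-oxaspiro[2.4]heptan-4-yl]but-2-en-1-ol
Conditions: i-Bu2AlH (2.5 equiv), CH2Cl2, −78 °C; aq. potassium sodium tartrate
Reagents that add atoms: none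
Why: 1,2-Reduction of the enoate gives the allylic alcohol without touching the alkene geometry or the epoxide.

Step 11
Reactants: 17 (2Z)-2-methyl-4-[(3S,4R,7R)-4-methyl-7-(propan-2-yl)-1-oxaspiro[2.4]heptan-4-yl]but-2-en-1-ol; 18 sodium benzenesulfinate
Product: 20 (3S,4R,7R)-4-[(2Z)-4-(benzenesulfonyl)-3-methylbut-2-en-1-yl]-4-methyl-7-(propan-2-yl)-1-oxaspiro[2.4]heptane, via allylic mesylate 19 (not isolated)
Conditions: MsCl, Et3N, CH2Cl2, −30 °C; solvent exchange; then PhSO2Na, DMF, 0 to 25 °C
Reagents that add atoms: methanesulfonyl chloride, CS(=O)(=O)Cl (its atoms stay in 19 only)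
Why: Mesylation under amine base, then SN2 displacement at the primary allylic carbon by the sulfur of the sulfinate, the standard route to allylic aryl sulfones; no allyl cation is formed, so the (Z)-alkene and the epoxide should survive.

Step 12
Reactants: 20 (3S,4R,7R)-4-[(2Z)-4-(benzenesulfonyl)-3-methylbut-2-en-1-yl]-4-methyl-7-(propan-2-yl)-1-oxaspiro[2.4]heptane
Product: 21 (1S,7R,10R)-3-(benzenesulfonyl)-4,7-dimethyl-10-(propan-2-yl)bicyclo[5.3.0]dec-4-en-1-ol (both epimers at the sulfonyl carbon)
Conditions: LiN(SiMe3)2 (1.1 equiv), THF–DMPU, −78 to 25 °C; aq. NH4Cl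
Reagents that add atoms: none
Why: The amide base removes the proton at C9, which is both allylic and α to the sulfonyl group, and the lithiated allyl sulfone attacks the epoxide methylene C8 opposite to its C–O bond (SN2), forming C8–C9 and freeing the C7 alkoxide. The closest known reaction type is the intramolecular alkylation of sulfone-stabilised allyl carbanions by epoxides, used to close carbocycles. The seven-membered ring closes in the endo sense with respect to the epoxide: both epoxide carbons enter the ring and the oxygen stays on ring atom C7. No stereocentre of the target is made here; C7 keeps the configuration from step 7 because its C–O bond is not broken, and the cis fusion follows because C2 and C8 both lie on the α face. C9 becomes a stereocentre without control, which does not matter because it is trigonal again after step 14. The step needs attack at C8 rather than C7, which is secured because C7 is fully substituted and closed to SN2. It needs α- rather than γ-attack of the ambident anion, which is the normal behaviour of lithiated allyl sulfones; γ-attack would also require a strained five-membered transition state. It needs the (Z)-alkene, which places C9 on the same side as C2; the E isomer could not close to a cycloheptene.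

Step 13
Reactants: 21 (1S,7R,10R)-3-(benzenesulfonyl)-4,7-dimethyl-10-(propan-2-yl)bicyclo[5.3.0]dec-4-en-1-ol
Product: 22 (1S,4R,5R,7R,10R)-3-(benzenesulfonyl)-4,5-epoxy-4,7-dimethyl-10-(propan-2-yl)bicyclo[5.3.0]decan-1-ol
Conditions: VO(acac)2 (cat.), t-BuOOH, PhH, 25 to 40 °C
Reagents that add atoms: tert-butyl hydroperoxide, CC(C)(C)OO
Why: Vanadium-catalysed hydroxyl-directed epoxidation: the C7 hydroxyl is bishomoallylic to C1=C10 through both ring arms, binds the vanadium peroxide and delivers oxygen to the β face, which sets C1. Undirected attack on this electron-poor alkene should be slow, and the β-epoxide cannot be opened by the C7 hydroxyl because both lie on the same face.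

Step 14
Reactants: 22 (1S,4R,5R,7R,10R)-3-(benzenesulfonyl)-4,5-epoxy-4,7-dimethyl-10-(propan-2-yl)bicyclo[5.3.0]decan-1-ol
Product: 23 (1S,5R,7R,10R)-4,7-dimethyl-10-(propan-2-yl)bicyclo[5.3.0]dec-3-ene-1,5-diol
Conditions: Na(Hg) (6%), Na2HPO4, MeOH–THF, −20 °C
Reagents that add atoms: none
Why: Reductive desulfonylation with β-elimination, the epoxide counterpart of the Julia elimination: electron transfer cleaves C9–S, and the C9 carbanion expels the epoxide oxygen from C10, giving the C9=C10 alkene and the C1 alkoxide with C1 unchanged. No free allyl anion is formed, so the alkene position is defined.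

Step 15
Reactants: 23 (1S,5R,7R,10R)-4,7-dimethyl-10-(propan-2-yl)bicyclo[5.3.0]dec-3-ene-1,5-diol; 24 4-methoxybenzoyl chloride
Product: 25 (1R,3R,7S,8R)-7-hydroxy-1,4-dimethyl-8-(propan-2-yl)bicyclo[5.3.0]dec-4-en-3-yl 4-methoxybenzoate
Conditions: pyridine, DMAP (cat.), CH2Cl2, 0 to 25 °C
Reagents that add atoms: none
Why: Acylation under nucleophilic catalysis takes the secondary allylic hydroxyl at C1; the tertiary C7 hydroxyl is too hindered to react under these conditions.

Step 16
Reactants: 25 (1R,3R,7S,8R)-7-hydroxy-1,4-dimethyl-8-(propan-2-yl)bicyclo[5.3.0]dec-4-en-3-yl 4-methoxybenzoate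
Product: 27 (1R,3R,4R,7S,8R)-4,7-dihydroxy-1,4-dimethyl-8-(propan-2-yl)bicyclo[5.3.0]decan-3-yl 4-methoxybenzoate, via hydroperoxide 26 (not isolated)
Conditions: Co(acac)2 (cat.), PhSiH3, O2 (1 atm), THF, 0 to 25 °C; then PPh3
Reagents that add atoms: dioxygen, O=O
Why: Mukaiyama hydration: hydrogen-atom transfer from a cobalt hydride to C9 gives the tertiary C10 radical (Markovnikov), O2 traps it and PPh3 reduces hydroperoxide 26. O2 should approach anti to the neighbouring C1 aroyloxy group and away from the β groups at C3 and C7, that is from the α face, which sets C10. The radical path leaves no cation for the C7 hydroxyl to trap.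

## Compound list

1 | (S)-(−)-limonene, (4S)-1-methyl-4-(prop-1-en-2-yl)cyclohex-1-ene | CC1=CC[C@H](CC1)C(C)=C | starting material
2 | (4S)-1-methyl-4-(propan-2-yl)cyclohex-1-ene | CC1=CC[C@H](CC1)C(C)C | intermediate
3 | ozonide of 2, (4S)-1-methyl-4-(propan-2-yl)-7,8,9-trioxabicyclo[4.2.1]nonane, formed and consumed in step 2 | CC12CC[C@@H](CC(OO1)O2)C(C)C | intermediate
4 | (3S)-6-oxo-3-(propan-2-yl)heptanal | O=CC[C@H](CCC(C)=O)C(C)C | intermediate
5 | (5R)-2-methyl-5-(propan-2-yl)cyclopent-1-ene-1-carbaldehyde | O=CC1=C(C)CC[C@@H]1C(C)C | intermediate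
6 | [(5R)-2-methyl-5-(propan-2-yl)cyclopent-1-en-1-yl]methanol | OCC1=C(C)CC[C@@H]1C(C)C | intermediate
7 | triethyl orthoacetate (1,1,1-triethoxyethane) | CCOC(C)(OCC)OCC | starting material
8 | ketene acetal, (5R)-1-{[(1-ethoxyethenyl)oxy]methyl}-2-methyl-5-(propan-2-yl)cyclopent-1-ene, formed and consumed in step 5 | C=C(OCC)OCC1=C(C)CC[C@@H]1C(C)C | intermediate
9 | ethyl 2-[(1R,3R)-1-methyl-2-methylidene-3-(propan-2-yl)cyclopentyl]acetate | CCOC(=O)C[C@@]1(C)CC[C@H](C(C)C)C1=C | intermediate
10 | ozonide of 9, ethyl 2-[(6R,9R)-6-methyl-9-(propan-2-yl)-1,2,4-trioxaspiro[4.4]nonan-6-yl]acetate (either configuration at the spiro carbon), formed and consumed in step 6 | CCOC(=O)C[C@@]1(C)CC[C@H](C(C)C)C12OCOO2 | intermediate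
11 | ethyl 2-[(1R,3R)-1-methyl-2-oxo-3-(propan-2-yl)cyclopentyl]acetate | CCOC(=O)C[C@@]1(C)CC[C@H](C(C)C)C1=O | intermediate
12 | trimethylsulfonium iodide | C[S+](C)C.[I-] | starting material
13 | ethyl 2-[(3S,4R,7R)-4-methyl-7-(propan-2-yl)-1-oxaspiro[2.4]heptan-4-yl]acetate (epoxide oxygen cis to methyl and isopropyl) | CCOC(=O)C[C@@]1(C)CC[C@H](C(C)C)[C@@]12CO2 | intermediate
14 | 2-[(3S,4R,7R)-4-methyl-7-(propan-2-yl)-1-oxaspiro[2.4]heptan-4-yl]acetaldehyde | O=CC[C@@]1(C)CC[C@H](C(C)C)[C@@]12CO2 | intermediate
15 | ethyl 2-[bis(2,2,2-trifluoroethoxy)phosphoryl]propanoate | CCOC(=O)C(C)P(=O)(OCC(F)(F)F)OCC(F)(F)F | starting material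
16 | ethyl (2Z)-2-methyl-4-[(3S,4R,7R)-4-methyl-7-(propan-2-yl)-1-oxaspiro[2.4]heptan-4-yl]but-2-enoate | CCOC(=O)/C(C)=C\C[C@@]1(C)CC[C@H](C(C)C)[C@@]12CO2 | intermediate
17 | (2Z)-2-methyl-4-[(3S,4R,7R)-4-methyl-7-(propan-2-yl)-1-oxaspiro[2.4]heptan-4-yl]but-2-en-1-ol | OC/C(C)=C\C[C@@]1(C)CC[C@H](C(C)C)[C@@]12CO2 | intermediate
18 | sodium benzenesulfinate | [Na+].[O-]S(=O)c1ccccc1 | starting material
19 | allylic mesylate, (2Z)-2-methyl-4-[(3S,4R,7R)-4-methyl-7-(propan-2-yl)-1-oxaspiro[2.4]heptan-4-yl]but-2-en-1-yl methanesulfonate, formed and consumed in step 11 | CS(=O)(=O)OC/C(C)=C\C[C@@]1(C)CC[C@H](C(C)C)[C@@]12CO2 | intermediate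
20 | (3S,4R,7R)-4-[(2Z)-4-(benzenesulfonyl)-3-methylbut-2-en-1-yl]-4-methyl-7-(propan-2-yl)-1-oxaspiro[2.4]heptane | O=S(=O)(C/C(C)=C\C[C@@]1(C)CC[C@H](C(C)C)[C@@]12CO2)c1ccccc1 | intermediate
21 | (1S,7R,10R)-3-(benzenesulfonyl)-4,7-dimethyl-10-(propan-2-yl)bicyclo[5.3.0]dec-4-en-1-ol (cis-fused; hydroxyl, methyl and isopropyl on one face; sulfonyl carbon either configuration) | CC1=CC[C@@]2(C)CC[C@H](C(C)C)[C@@]2(O)CC1S(=O)(=O)c1ccccc1 | intermediate
22 | (1S,4R,5R,7R,10R)-3-(benzenesulfonyl)-4,5-epoxy-4,7-dimethyl-10-(propan-2-yl)bicyclo[5.3.0]decan-1-ol (epoxide oxygen on the face of the hydroxyl) | C[C@@]12O[C@@H]1C[C@@]3(C)CC[C@H](C(C)C)[C@@]3(O)CC2S(=O)(=O)c1ccccc1 | intermediate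
23 | (1S,5R,7R,10R)-4,7-dimethyl-10-(propan-2-yl)bicyclo[5.3.0]dec-3-ene-1,5-diol | O[C@@H]1C[C@@]2(C)CC[C@H](C(C)C)[C@@]2(O)CC=C1C | intermediate
24 | 4-methoxybenzoyl chloride | COc1ccc(cc1)C(Cl)=O | starting material
25 | (1R,3R,7S,8R)-7-hydroxy-1,4-dimethyl-8-(propan-2-yl)bicyclo[5.3.0]dec-4-en-3-yl 4-methoxybenzoate | COc1ccc(C(=O)O[C@@H]2C[C@@]3(C)CC[C@H](C(C)C)[C@@]3(O)CC=C2C)cc1 | intermediate
26 | hydroperoxide, (1R,3R,4R,7S,8R)-4-hydroperoxy-7-hydroxy-1,4-dimethyl-8-(propan-2-yl)bicyclo[5.3.0]decan-3-yl 4-methoxybenzoate, formed and consumed in step 16 | COc1ccc(C(=O)O[C@@H]2C[C@@]3(C)CC[C@H](C(C)C)[C@@]3(O)CC[C@@]2(C)OO)cc1 | intermediate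
27 | (1R,3R,4R,7S,8R)-4,7-dihydroxy-1,4-dimethyl-8-(propan-2-yl)bicyclo[5.3.0]decan-3-yl 4-methoxybenzoate | COc1ccc(C(=O)O[C@@H]2C[C@@]3(C)CC[C@H](C(C)C)[C@@]3(O)CC[C@@]2(C)O)cc1 | target

## Step count and least certain steps

Total: 16 steps. Longest linear sequence: 16 steps (1 to 27).

**Step 12 (key step).** The closure may be slow, because the carbanion has to reach a methylene that hangs on a fully substituted carbon through a seven-membered transition state. The lithiated sulfone could then be consumed by base-promoted isomerisation of the epoxide to an allylic alcohol or by intermolecular opening. Fallback: make the same C8–C9 bond between two molecules and close the ring elsewhere. Starting from aldehyde 14, Wittig methylenation with Ph3P=CH2 gives the allyl epoxide F1. The lithium anion of methallyl phenyl sulfone, with BF3·OEt2 activation, opens F1 at C8 to give the open-chain diene hydroxy sulfone F2. Ring-closing metathesis with second-generation Grubbs catalyst forms C1=C10 and returns to the route at 21.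

**Step 13.** Oxygen delivery from the C7 hydroxyl may fail, through low conversion or attack on the α face, because the hydroxyl is tertiary and two carbons removed from the alkene and because the C9 sulfonyl group deactivates and may shield the alkene.

**Step 16.** Capture of the C10 radical by O2 may show poor facial discrimination, because O2 is small and the radical is planar; simple reduction of the alkene can also compete.

**Step 7.** The basic ylide may enolise the hindered ketone instead of adding, which returns ketone and can epimerise C6. Fallback: a less basic one-carbon nucleophile at low temperature. Starting from 11, chloromethyllithium made in the flask (ICH2Cl, MeLi·LiBr, THF, −78 °C) adds from the same face to give, as its alkoxide, the chlorohydrin F3. F3 closes to the epoxide on warming and returns to the route at 13.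

**Step 11.** The allylic mesylate may ionise, with loss of the (Z) geometry or allylic transposition, and the sulfinate may react in part at oxygen. Fallback: bring in sulfur at the sulfide level without a sulfonate ester. Starting from 17, PhSSPh and n-Bu3P give the allylic phenyl sulfide F4. Oxidation with H2O2 and (NH4)6Mo7O24 in EtOH converts F4 into the sulfone without touching the trisubstituted alkene and returns to the route at 20.

## Further compounds

F1 | step 12 | (3S,4R,7R)-4-methyl-7-(propan-2-yl)-4-(prop-2-en-1-yl)-1-oxaspiro[2.4]heptane | C=CC[C@@]1(C)CC[C@H](C(C)C)[C@@]12CO2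
F2 | step 12 | (1S,2R,5R)-1-[2-(benzenesulfonyl)-3-methylbut-3-en-1-yl]-2-methyl-5-(propan-2-yl)-2-(prop-2-en-1-yl)cyclopentan-1-ol (sulfonyl carbon either configuration) | C=CC[C@@]1(C)CC[C@H](C(C)C)[C@@]1(O)CC(C(C)=C)S(=O)(=O)c1ccccc1
F3 | step 7 | ethyl 2-[(1R,2S,3R)-2-(chloromethyl)-2-hydroxy-1-methyl-3-(propan-2-yl)cyclopentyl]acetate | CCOC(=O)C[C@@]1(C)CC[C@H](C(C)C)[C@@]1(O)CCl
F4 | step 11 | (3S,4R,7R)-4-methyl-4-[(2Z)-3-methyl-4-(phenylsulfanyl)but-2-en-1-yl]-7-(propan-2-yl)-1-oxaspiro[2.4]heptane | c1ccccc1SC/C(C)=C\C[C@@]1(C)CC[C@H](C(C)C)[C@@]12CO2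
A1 | alternative 1 | 2-methyl-2-(4-methylpent-3-en-1-yl)cycloheptane-1,3-dione | CC(C)=CCCC1(C)C(=O)CCCCC1=O
A2 | alternative 1 | (1S,7S,8R)-7-hydroxy-1-methyl-8-(prop-1-en-2-yl)bicyclo[5.3.0]decan-2-one (cis-fused) | O=C2[C@@]3(C)CC[C@H](C(C)=C)[C@@]3(O)CCCC2
A3 | alternative 2 | (6R)-3-chloro-3,7-dimethyl-6-(5-methylfuran-2-yl)octan-2-one | CC(=O)C(C)(Cl)CC[C@H](C(C)C)c1ccc(C)o1
A4 | alternative 2 | cyclopentane-fused 8-oxabicyclo[3.2.1]oct-6-en-3-one with a C7–O–C10 bridge and a C2 ketone | C1C(=O)[C@@]2(C)CC[C@H](C(C)C)[C@]23O[C@@]1(C)C=C3
A5 | alternative 3 | (6R)-3,10-dimethyl-6-(propan-2-yl)cyclodec-2-ene-1,7-dione | O=C1C=C(C)CC[C@H](C(C)C)C(=O)CCC1C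
A6 | alternative 3 | (1R,7S,8R)-7-hydroxy-1,4-dimethyl-8-(propan-2-yl)bicyclo[5.3.0]decan-3-one (cis-fused, C4 either configuration) | O=C2C[C@@]3(C)CC[C@H](C(C)C)[C@@]3(O)CCC2C
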